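**Retrosynthetic overview**
1. The benzoquinone is unveiled last, by oxidative demethylation of the 2,5-dimethoxyphenyl ether.
2. The side chain is cut C10 + C10 at ring–CH2|CH2–C(Me)=. An α-cyclogeranyl Grignard reagent meets an (E,E)-8-bromogeranyl arene, so both E alkenes come ready-made from geranyl bromide.
3. Key cut, ring C1–CH2: a hydroxymethyl anion (LiCH2O–, polarity-reversed formaldehyde) is delivered by a Still–Wittig [2,3]-shift to the former β-carbon of 2,4,4-trimethylcyclohexenone. The shift copies a CBS-set carbinol centre onto C1.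
4. Arene arm: ortho-lithiated 1,4-dimethoxybenzene plus geranyl bromide, then SeO2 oxidation of the terminal E-methyl group and bromination.
5. Ring order: no ring is built. The cyclohexene ring is bought as the enone, and the quinone ring is bought as 1,4-dimethoxybenzene.

Assumption: the [C@H] centre of the given SMILES is read as (R), the same spatial arrangement as in (R)-α-ionone, and both chain alkenes are E.

Step 1
Reactants: 1 2,4,4-trimethylcyclohex-2-en-1-one
Product: 2 (1S)-2,4,4-trimethylcyclohex-2-en-1-ol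
Conditions: (R)-2-methyl-CBS-oxazaborolidine [(3aR)-1-methyl-3,3-diphenyltetrahydro-1H,3H-pyrrolo[1,2-c][1,3,2]oxazaborole, 10 mol%], BH3·SMe2, THF, −20 °C; H2O quench
Reagents that add atoms: none
Why: Corey–Bakshi–Shibata reduction, in which the oxazaborolidine–borane complex binds the ketone with the bulkier 2-methylalkenyl arm pointing away and passes hydride to one carbonyl face only, so the (R)-catalyst gives the (S)-carbinol by clean 1,2-reduction while the hindered trisubstituted alkene is not hydroborated at this temperature.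

Step 2
Reactants: 2 (1S)-2,4,4-trimethylcyclohex-2-en-1-ol; 3 tributyl(iodomethyl)stannane
Product: 5 tributyl({[(1S)-2,4,4-trimethylcyclohex-2-en-1-yl]oxy}methyl)stannane, via potassium alkoxide 4 (not isolated)
Conditions: KH, THF, 0 °C; then 3, 0 °C → rt
Reagents that add atoms: none
Why: Williamson ether synthesis, an SN2 displacement of the unhindered primary iodide of 3 by alkoxide 4 that does not touch the C–O stereocentre.

Step 3 (key step)
Reactants: 5 tributyl({[(1S)-2,4,4-trimethylcyclohex-2-en-1-yl]oxy}methyl)stannane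
Product: 8 [(1R)-2,6,6-trimethylcyclohex-2-en-1-yl]methanol, via alkoxymethyllithium 6 (not isolated), via lithium alkoxide 7 (not isolated)
Conditions: nBuLi (1.2 equiv), THF, −78 → −40 °C; H2O quench
Reagents that add atoms: none
Why: Still–Wittig [2,3]-sigmatropic rearrangement, in which tin–lithium exchange turns the O–CH2 carbon (formaldehyde level and normally electrophilic) into a hydroxymethyl-anion synthon that bonds to the alkene carbon next to the gem-dimethyl group (the former β-carbon of enone 1 and likewise a natural electrophile), and because the five-membered transition state is suprafacial the new C–C bond forms on the ring face that carried oxygen, so the (S)-carbinol centre is relayed into the (R)-configured ring stereocentre while the alkene moves into its final 2,3-position.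

Step 4
Reactants: 8 [(1R)-2,6,6-trimethylcyclohex-2-en-1-yl]methanol
Product: 10 (6R)-6-(iodomethyl)-1,5,5-trimethylcyclohex-1-ene, via alkoxyphosphonium iodide 9 (not isolated)
Conditions: PPh3, imidazole, I2, toluene, rt → 60 °C
Reagents that add atoms: iodine, [I][I]
Why: Appel-type (Garegg–Samuelsson) iodination, an SN2 attack of iodide on the primary carbon of alkoxyphosphonium salt 9 under near-neutral conditions that leaves the neighbouring stereocentre and the ring alkene where they are.

Step 5
Reactants: 11 1,4-dimethoxybenzene; 12 geranyl bromide [(2E)-1-bromo-3,7-dimethylocta-2,6-diene]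
Product: 14 2-[(2E)-3,7-dimethylocta-2,6-dien-1-yl]-1,4-dimethoxybenzene, via 2,5-dimethoxyphenyllithium 13 (not isolated)
Conditions: nBuLi, TMEDA, THF, 0 °C; then 12, −78 °C → rt
Reagents that add atoms: none
Why: Directed ortho-lithiation followed by SN2 allylation, the methoxy groups steering nBuLi to the only type of ring C–H present and the aryllithium attacking the primary carbon of 12 so that the E alkene is kept.

Step 6
Reactants: 14 2-[(2E)-3,7-dimethylocta-2,6-dien-1-yl]-1,4-dimethoxybenzene
Product: 15 (2E,6E)-8-(2,5-dimethoxyphenyl)-2,6-dimethylocta-2,6-dien-1-ol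
Conditions: SeO2 (0.3 equiv), tBuOOH (2.5 equiv), salicylic acid (0.1 equiv), CH2Cl2, 0 °C → rt
Reagents that add atoms: tert-butyl hydroperoxide, CC(C)(C)OO
Why: Sharpless–Umbreit catalytic SeO2 allylic oxidation (ene reaction then [2,3]-shift), which picks the terminal isopropylidene group as the most accessible alkene and oxidises its E-methyl group, giving the (E)-allylic alcohol.

Step 7
Reactants: 15 (2E,6E)-8-(2,5-dimethoxyphenyl)-2,6-dimethylocta-2,6-dien-1-ol
Product: 16 2-[(2E,6E)-8-bromo-3,7-dimethylocta-2,6-dien-1-yl]-1,4-dimethoxybenzene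
Conditions: PBr3 (0.4 equiv), Et2O, −10 °C, 30 min
Reagents that add atoms: phosphorus tribromide, BrP(Br)Br
Why: SN2 bromination through a phosphite ester, fast at low temperature at the primary allylic carbon so that neither allylic transposition nor E/Z scrambling sets in.

Step 8
Reactants: 10 (6R)-6-(iodomethyl)-1,5,5-trimethylcyclohex-1-ene; 16 2-[(2E,6E)-8-bromo-3,7-dimethylocta-2,6-dien-1-yl]-1,4-dimethoxybenzene
Product: 19 2-{(2E,6E)-3,7-dimethyl-9-[(1R)-2,6,6-trimethylcyclohex-2-en-1-yl]nona-2,6-dien-1-yl}-1,4-dimethoxybenzene, via alkyllithium 17 (not isolated), via alkylmagnesium bromide 18 (not isolated)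
Conditions: 10, tBuLi (2.1 equiv), pentane/Et2O, −78 °C; MgBr2·OEt2, −78 → 0 °C; added quickly to 16 + Li2CuCl4 (5 mol%), THF, −40 → 0 °C
Reagents that add atoms: none
Why: Kochi–Schlosser copper-catalysed Grignard–allyl bromide cross-coupling, in which iodine–lithium exchange and transmetalation make the CH2 carbon of 10 nucleophilic and fast addition in THF keeps copper as a dialkylcuprate that substitutes at the primary α-carbon of 16 (SN2 rather than SN2′) with the E geometry kept, the ring stereocentre being a non-acidic spectator.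

Step 9
Reactants: 19 2-{(2E,6E)-3,7-dimethyl-9-[(1R)-2,6,6-trimethylcyclohex-2-en-1-yl]nona-2,6-dien-1-yl}-1,4-dimethoxybenzene
Product: 20 2-{(2E,6E)-3,7-dimethyl-9-[(1R)-2,6,6-trimethylcyclohex-2-en-1-yl]nona-2,6-dien-1-yl}cyclohexa-2,5-diene-1,4-dione
Conditions: (NH4)2Ce(NO3)6 (2.5 equiv), MeCN/THF/H2O, 0 °C, 20 min
Reagents that add atoms: water, O
Why: Oxidative demethylation of a hydroquinone dimethyl ether by tetravalent cerium, two one-electron oxidations of the electron-rich arene each followed by ipso attack of water and loss of methanol, which is much faster at 0 °C than any attack on the isolated trisubstituted alkenes and does not touch the stereocentre.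

**Compound list**
1 | 2,4,4-trimethylcyclohex-2-en-1-one | CC1=CC(C)(C)CCC1=O | starting material
2 | (1S)-2,4,4-trimethylcyclohex-2-en-1-ol | CC1=CC(C)(C)CC[C@@H]1O | intermediate
3 | tributyl(iodomethyl)stannane | IC[Sn](CCCC)(CCCC)CCCC | starting material
4 | potassium (1S)-2,4,4-trimethylcyclohex-2-en-1-olate (not isolated) | CC1=CC(C)(C)CC[C@@H]1[O-].[K+] | intermediate
5 | tributyl({[(1S)-2,4,4-trimethylcyclohex-2-en-1-yl]oxy}methyl)stannane | CC1=CC(C)(C)CC[C@@H]1OC[Sn](CCCC)(CCCC)CCCC | intermediate
6 | {[(1S)-2,4,4-trimethylcyclohex-2-en-1-yl]oxy}methyllithium (not isolated) | CC1=CC(C)(C)CC[C@@H]1OC[Li] | intermediate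
7 | lithium [(1R)-2,6,6-trimethylcyclohex-2-en-1-yl]methanolate (not isolated) | CC1=CCCC(C)(C)[C@H]1C[O-].[Li+] | intermediate
8 | [(1R)-2,6,6-trimethylcyclohex-2-en-1-yl]methanol, (R)-α-cyclogeraniol | CC1=CCCC(C)(C)[C@H]1CO | intermediate
9 | {[(1R)-2,6,6-trimethylcyclohex-2-en-1-yl]methoxy}triphenylphosphonium iodide (not isolated) | CC1=CCCC(C)(C)[C@H]1CO[P+](c1ccccc1)(c1ccccc1)c1ccccc1.[I-] | intermediate
10 | (6R)-6-(iodomethyl)-1,5,5-trimethylcyclohex-1-ene | CC1=CCCC(C)(C)[C@H]1CI | intermediate
11 | 1,4-dimethoxybenzene | COc1ccc(OC)cc1 | starting material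
12 | geranyl bromide, (2E)-1-bromo-3,7-dimethylocta-2,6-diene | CC(C)=CCC/C(C)=C/CBr | starting material
13 | 2,5-dimethoxyphenyllithium (not isolated) | COc1ccc(OC)c([Li])c1 | intermediate
14 | 2-[(2E)-3,7-dimethylocta-2,6-dien-1-yl]-1,4-dimethoxybenzene | CC(C)=CCC/C(C)=C/Cc1cc(OC)ccc1OC | intermediate
15 | (2E,6E)-8-(2,5-dimethoxyphenyl)-2,6-dimethylocta-2,6-dien-1-ol | OC/C(C)=C/CC/C(C)=C/Cc1cc(OC)ccc1OC | intermediate
16 | 2-[(2E,6E)-8-bromo-3,7-dimethylocta-2,6-dien-1-yl]-1,4-dimethoxybenzene | BrC/C(C)=C/CC/C(C)=C/Cc1cc(OC)ccc1OC | intermediate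
17 | [(1R)-2,6,6-trimethylcyclohex-2-en-1-yl]methyllithium (not isolated) | CC1=CCCC(C)(C)[C@H]1C[Li] | intermediate
18 | [(1R)-2,6,6-trimethylcyclohex-2-en-1-yl]methylmagnesium bromide (not isolated) | CC1=CCCC(C)(C)[C@H]1C[Mg]Br | intermediate
19 | 2-{(2E,6E)-3,7-dimethyl-9-[(1R)-2,6,6-trimethylcyclohex-2-en-1-yl]nona-2,6-dien-1-yl}-1,4-dimethoxybenzene | CC1=CCCC(C)(C)[C@H]1CC/C(C)=C/CC/C(C)=C/Cc1cc(OC)ccc1OC | intermediate
20 | 2-{(2E,6E)-3,7-dimethyl-9-[(1R)-2,6,6-trimethylcyclohex-2-en-1-yl]nona-2,6-dien-1-yl}cyclohexa-2,5-diene-1,4-dione | CC1=CCCC(C)(C)[C@H]1CC/C(C)=C/CC/C(C)=C/CC1=CC(=O)C=CC1=O | target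

**Totals**
- Total step count: 9.
- Longest linear sequence: 6 steps (1, 2, 3, 4, 8, 9). The arene arm (5, 6, 7) joins at step 8.

**Steps most likely to fail**

Step 3 is most at risk. The carbanion has to bond to an alkene carbon flanked by a quaternary centre, so a [1,2]-shift or plain protonation to the methyl ether may compete.
- The fallback sets out from 2 and comes back at 8, replacing steps 2 and 3.
- Alcohol 2 is heated with N,N-dimethylformamide dimethyl acetal in xylene. This is a Büchi [2,3]-rearrangement, a neutral thermal carbene variant that is again suprafacial and needs neither tin nor an organolithium.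
- It gives (1R)-N,N,2,6,6-pentamethylcyclohex-2-ene-1-carboxamide F1, which LiH2NBH3 in THF reduces to 8.

Step 8 is second. SN2′ attack at the γ-carbon of 16 or homocoupling of the organometallic would cost the most advanced material.
- The fallback sets out from 10 (together with 16) and comes back at 19.
- The iodide of 10 is displaced by PhSO2Na in DMF to give ({[(1R)-2,6,6-trimethylcyclohex-2-en-1-yl]methyl}sulfonyl)benzene F2.
- F2 is deprotonated with nBuLi in THF/DMPU at −78 °C and alkylated by 16. The soft sulfonyl carbanion reacts only at the primary carbon.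
- The product is 2-{(2E,6E)-3,7-dimethyl-9-(phenylsulfonyl)-9-[(1R)-2,6,6-trimethylcyclohex-2-en-1-yl]nona-2,6-dien-1-yl}-1,4-dimethoxybenzene F3, formed as both epimers at C9.
- Mg turnings in MeOH remove the sulfonyl group and erase the extra centre to give 19.

Step 6 is third. Over-oxidation to the enal is likely, and so is attack at the inner alkene or at the doubly activated ArCH2 group.
- The fallback sets out from 14 and comes back at 16, replacing steps 6 and 7.
- The terminal alkene is epoxidised with mCPBA in CH2Cl2 at −20 °C to give racemic 2-[(2E)-5-(3,3-dimethyloxiran-2-yl)-3-methylpent-2-en-1-yl]-1,4-dimethoxybenzene F4.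
- Al(OiPr)3 in refluxing toluene isomerises F4 to racemic (6E)-8-(2,5-dimethoxyphenyl)-2,6-dimethylocta-1,6-dien-3-ol F5.
- PBr3 in Et2O brominates F5 with allylic transposition (SN2′) to the more stable primary E bromide 16, in which the temporary stereocentre has vanished.

**Further compounds**
F1 | step 3 | (1R)-N,N,2,6,6-pentamethylcyclohex-2-ene-1-carboxamide | CC1=CCCC(C)(C)[C@H]1C(=O)N(C)C
F2 | step 8 | ({[(1R)-2,6,6-trimethylcyclohex-2-en-1-yl]methyl}sulfonyl)benzene | CC1=CCCC(C)(C)[C@H]1CS(=O)(=O)c1ccccc1
F3 | step 8 | 2-{(2E,6E)-3,7-dimethyl-9-(phenylsulfonyl)-9-[(1R)-2,6,6-trimethylcyclohex-2-en-1-yl]nona-2,6-dien-1-yl}-1,4-dimethoxybenzene (both C9 epimers) | CC1=CCCC(C)(C)[C@H]1C(C/C(C)=C/CC/C(C)=C/Cc1cc(OC)ccc1OC)S(=O)(=O)c1ccccc1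
F4 | step 6 | 2-[(2E)-5-(3,3-dimethyloxiran-2-yl)-3-methylpent-2-en-1-yl]-1,4-dimethoxybenzene (racemic) | CC1(C)OC1CC/C(C)=C/Cc1cc(OC)ccc1OC
F5 | step 6 | (6E)-8-(2,5-dimethoxyphenyl)-2,6-dimethylocta-1,6-dien-3-ol (racemic) | C=C(C)C(O)CC/C(C)=C/Cc1cc(OC)ccc1OC
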